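**Retrosynthetic overview**

1. Target 12 ← hydroxide opening of the O7–C(=O) lactone bond and cleavage of the O5 and O4′ methyl ethers of lactone 9.
2. Lactone 9 ← 7-hydroxy-8-(1-phenylvinyl)flavone 7 + CO. The strategy rests on the C8 side chain CH(Ph)–CH2–CO2H lying ortho to the 7-OH of ring A: the carboxyl carbon is CO, and a chiral Pd–H makes the CH2–C(=O) bond, the O7–C(=O) bond and the benzylic C–H stereocentre in one step.
3. 7 ← Suzuki coupling at C8 of the 7-hydroxy-8-iodoflavone 5 with 1-phenylvinyl boronate 6; 5 ← C8 iodination of the 5-O-methyl-7-O-MOM ether of acacetin 1.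
4. Ring order: rings A, B and C of the flavone are bought intact in acacetin; the only ring formed is the six-membered lactone (step 6), which is reopened in step 8.

Key step: step 6

Remark: the sense of induction of the chiral bisphosphine in step 6 is assumed to be assigned on the model substrate 2-(1-phenylvinyl)phenol, and the ligand antipode that gives the (R)-lactone is the one used.

**Step 1**
Reactants: 1 acacetin
Product: 2 5-hydroxy-7-(methoxymethoxy)-2-(4-methoxyphenyl)chromen-4-one
Conditions: MOMCl (1.2 equiv), K2CO3, acetone, rt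
Reagents that add atoms: chloromethyl methyl ether COCCl
Why: Williamson-type O-alkylation in which the acidic, unchelated 7-OH reacts while the 5-OH stays hydrogen-bonded to the C4 carbonyl; an acetal is used instead of an allyl ether because an ortho-allyloxy aryl iodide would undergo 5-exo carbopalladation in the later Pd-catalysed coupling.

**Step 2**
Reactants: 2 5-hydroxy-7-(methoxymethoxy)-2-(4-methoxyphenyl)chromen-4-one
Product: 3 5-methoxy-7-(methoxymethoxy)-2-(4-methoxyphenyl)chromen-4-one
Conditions: MeI (3 equiv), K2CO3, DMF, 50 °C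
Reagents that add atoms: iodomethane CI
Why: Williamson O-methylation of the chelated 5-OH under forcing conditions; the MOM acetal is stable to base.

**Step 3**
Reactants: 3 5-methoxy-7-(methoxymethoxy)-2-(4-methoxyphenyl)chromen-4-one
Product: 4 8-iodo-5-methoxy-7-(methoxymethoxy)-2-(4-methoxyphenyl)chromen-4-one
Conditions: NIS (1.1 equiv), DMF, rt to 50 °C, dark
Reagents that add atoms: N-iodosuccinimide O=C1CCC(=O)N1I
Why: Electrophilic aromatic iodination (SEAr) under neutral conditions; with O5 alkylated and no longer chelated, 5,7-dialkoxyflavones are iodinated at C8 (ortho to O7, para to O5) and not at the more crowded C6, while ring B and C3 are deactivated by conjugation with the carbonyl.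

**Step 4**
Reactants: 4 8-iodo-5-methoxy-7-(methoxymethoxy)-2-(4-methoxyphenyl)chromen-4-one
Product: 5 7-hydroxy-8-iodo-5-methoxy-2-(4-methoxyphenyl)chromen-4-one
Conditions: 2 M HCl, MeOH/THF, 45 °C
Reagents that add atoms: none
Why: Acid-catalysed acetal cleavage of the phenolic MOM ether through the oxocarbenium ion; aryl iodide, methyl ethers and chromone tolerate dilute HCl, and freeing O7 at this stage avoids any acid treatment of the later 1,1-diarylethylene.

**Step 5**
Reactants: 5 7-hydroxy-8-iodo-5-methoxy-2-(4-methoxyphenyl)chromen-4-one; 6 1-phenylvinylboronic acid pinacol ester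
Product: 7 7-hydroxy-5-methoxy-2-(4-methoxyphenyl)-8-(1-phenylethenyl)chromen-4-one
Conditions: Pd(OAc)2 (5 mol%), SPhos (10 mol%), K3PO4 (3.5 equiv), 6 (1.5 equiv), dioxane/H2O 5:1, 85 °C
Reagents that add atoms: none
Why: Suzuki–Miyaura coupling; free ortho-iodophenols are competent partners, the bulky electron-rich SPhos ligand supports oxidative addition and transmetalation at the di-ortho-substituted iodide, and no tethered alkene is present to divert the aryl–Pd intermediate.

**Step 6**
Reactants: 7 7-hydroxy-5-methoxy-2-(4-methoxyphenyl)-8-(1-phenylethenyl)chromen-4-one; 8 carbon monoxide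
Product: 9 (10R)-5-methoxy-2-(4-methoxyphenyl)-10-phenyl-9,10-dihydro-4H,8H-pyrano[2,3-h]chromene-4,8-dione (the (R)-4-phenyl-dihydrocoumarin-type lactone between O7 and the C8 side chain)
Conditions: Pd2(dba)3 (2.5 mol%), chiral bisphosphine L* (P-chiral bis(dihydrobenzooxaphosphole) of the WingPhos type, or DTBM-SEGPHOS; 6 mol%), anhydrous TsOH (10 mol%), CO (20 bar), toluene, 70 °C
Reagents that add atoms: none
Why: Pd(0) and TsOH give a cationic L*Pd–H that adds across the 1,1-diarylethylene with H to the diaryl carbon and Pd to CH2; CO inserts into the primary Pd–alkyl and the acyl–Pd is captured by the neighbouring 7-OH, releasing the lactone and Pd–H. This is the known Pd-catalysed asymmetric intramolecular hydroesterification of 2-(1-arylvinyl)phenols to 4-aryl-3,4-dihydrocoumarins, applied here to a more congested, di-ortho-oxygenated aryl. The six-membered lactone closes by intramolecular O-acylation of O7 at the acyl–Pd carbon (6-exo-trig acyl substitution, or C–O reductive elimination from the Pd(acyl)(phenoxide) chelate). The benzylic stereocentre (C10) is set in the hydropalladation: the chiral bisphosphine selects the alkene face by differentiating phenyl from the bulkier flavone aryl carrying the coordinating 7-OH, and the CO pressure should keep insertion faster than β-hydride elimination so that this choice is not eroded. Anti-Markovnikov carbonylation is secured by the 1,1-diaryl substitution, because the tertiary dibenzylic Pd–alkyl cannot insert CO and only reverts to alkene. Chemoselectivity rests on O7 being the only free hydroxyl (O5 and O4′ are methylated) and on the inertness of the trisubstituted chromone C2=C3 bond towards Pd–H.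

**Step 7**
Reactants: 9 (10R)-5-methoxy-2-(4-methoxyphenyl)-10-phenyl-9,10-dihydro-4H,8H-pyrano[2,3-h]chromene-4,8-dione
Product: 10 (10R)-5-hydroxy-2-(4-hydroxyphenyl)-10-phenyl-9,10-dihydro-4H,8H-pyrano[2,3-h]chromene-4,8-dione
Conditions: BBr3 (6 equiv), CH2Cl2, −78 °C to rt; ice-water quench
Reagents that add atoms: none
Why: Lewis-acid ether cleavage (O-coordination, bromide SN2 at methyl), chelation-assisted at O5 and driven by excess reagent at O4′; the aryl lactone has no alkyl C–O bond to cleave and the stereocentre is not alpha to the carbonyl, so the configuration should be retained.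

**Step 8**
Reactants: 10 (10R)-5-hydroxy-2-(4-hydroxyphenyl)-10-phenyl-9,10-dihydro-4H,8H-pyrano[2,3-h]chromene-4,8-dione
Product: 12 (3R)-3-[5,7-dihydroxy-2-(4-hydroxyphenyl)-4-oxochromen-8-yl]-3-phenylpropanoic acid (target), via ring-opened trilithium salt 11 (not isolated)
Conditions: LiOH·H2O (4 equiv), degassed THF/H2O, 0 °C to rt; then 1 M HCl to pH 3–4 at 0 °C, EtOAc extraction, concentration without heating
Reagents that add atoms: lithium hydroxide [Li+].[OH-]
Why: Saponification (BAc2) of the activated aryl lactone to the carboxylate/phenoxide, then protonation under cold, weakly acidic conditions that avoid relactonisation; the stereocentre is beta to the carboxylate and non-enolisable, so it is untouched.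

**Compound list**

1 | acacetin (5,7-dihydroxy-2-(4-methoxyphenyl)chromen-4-one) | COc1ccc(cc1)-c1cc(=O)c2c(O)cc(O)cc2o1 | starting material
2 | 5-hydroxy-7-(methoxymethoxy)-2-(4-methoxyphenyl)chromen-4-one | COCOc1cc(O)c2c(=O)cc(-c3ccc(OC)cc3)oc2c1 | intermediate
3 | 5-methoxy-7-(methoxymethoxy)-2-(4-methoxyphenyl)chromen-4-one | COCOc1cc(OC)c2c(=O)cc(-c3ccc(OC)cc3)oc2c1 | intermediate
4 | 8-iodo-5-methoxy-7-(methoxymethoxy)-2-(4-methoxyphenyl)chromen-4-one | COCOc1cc(OC)c2c(=O)cc(-c3ccc(OC)cc3)oc2c1I | intermediate
5 | 7-hydroxy-8-iodo-5-methoxy-2-(4-methoxyphenyl)chromen-4-one | Oc1cc(OC)c2c(=O)cc(-c3ccc(OC)cc3)oc2c1I | intermediate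
6 | 1-phenylvinylboronic acid pinacol ester | C=C(c1ccccc1)B1OC(C)(C)C(C)(C)O1 | starting material
7 | 7-hydroxy-5-methoxy-2-(4-methoxyphenyl)-8-(1-phenylethenyl)chromen-4-one | C=C(c1ccccc1)c1c(O)cc(OC)c2c(=O)cc(-c3ccc(OC)cc3)oc12 | intermediate
8 | carbon monoxide | [C-]#[O+] | starting material
9 | (10R)-5-methoxy-2-(4-methoxyphenyl)-10-phenyl-9,10-dihydro-4H,8H-pyrano[2,3-h]chromene-4,8-dione | O=C1C[C@H](c2ccccc2)c2c(O1)cc(OC)c1c(=O)cc(-c3ccc(OC)cc3)oc21 | intermediate
10 | (10R)-5-hydroxy-2-(4-hydroxyphenyl)-10-phenyl-9,10-dihydro-4H,8H-pyrano[2,3-h]chromene-4,8-dione | O=C1C[C@H](c2ccccc2)c2c(O1)cc(O)c1c(=O)cc(-c3ccc(O)cc3)oc21 | intermediate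
11 | trilithium (3R)-3-[5-hydroxy-7-oxido-2-(4-oxidophenyl)-4-oxochromen-8-yl]-3-phenylpropanoate | [Li+].[Li+].[Li+].[O-]C(=O)C[C@H](c1ccccc1)c1c([O-])cc(O)c2c(=O)cc(-c3ccc([O-])cc3)oc12 | intermediate (not isolated)
12 | (3R)-3-[5,7-dihydroxy-2-(4-hydroxyphenyl)-4-oxochromen-8-yl]-3-phenylpropanoic acid | O=C(O)C[C@H](c1ccccc1)c1c(O)cc(O)c2c(=O)cc(-c3ccc(O)cc3)oc12 | target

**Step count**

Total steps: 8. Longest linear sequence: 8 steps (1 to 12).

**Steps most likely to fail**

Step 6. Hydropalladation of the twisted, di-ortho-oxygenated 1,1-diarylethylene may be too slow to compete with acid-induced oligomerisation of the alkene, and discrimination between phenyl and the flavone aryl may be weak. The fallback sets out from 4 and builds the stereocentre by conjugate addition. A Heck reaction of 4 with methyl acrylate (Pd(OAc)2, Bu4NCl, NaHCO3, DMF, 80 °C) should give methyl (E)-3-[5-methoxy-7-(methoxymethoxy)-2-(4-methoxyphenyl)-4-oxochromen-8-yl]prop-2-enoate F1. A Hayashi–Miyaura addition of phenylboronic acid ([RhCl(C2H4)2]2, chiral diene, KOH, dioxane/H2O, 50 °C; ligand antipode chosen for R) should give methyl (3R)-3-[5-methoxy-7-(methoxymethoxy)-2-(4-methoxyphenyl)-4-oxochromen-8-yl]-3-phenylpropanoate F2; the 2-aryl chromone enone is not an acceptor under these conditions. Cleavage of the MOM group (2 M HCl, MeOH, 45 °C) should give methyl (3R)-3-[7-hydroxy-5-methoxy-2-(4-methoxyphenyl)-4-oxochromen-8-yl]-3-phenylpropanoate F3, and lactonisation (cat. TsOH, toluene, 90 °C) returns to the route at 9.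

Step 5. Oxidative addition and transmetalation at the electron-rich, di-ortho-substituted iodophenoxide may be slow, so that hydrodeiodination and protodeboronation of the α-styrenyl boronate take over. The fallback sets out from 4 and forms the alkene by a carbene route instead of transmetalation. A Barluenga coupling of 4 with acetophenone N-tosylhydrazone (Pd2(dba)3, XPhos, LiOtBu, dioxane, 100 °C) should give 5-methoxy-7-(methoxymethoxy)-2-(4-methoxyphenyl)-8-(1-phenylethenyl)chromen-4-one F4. Non-protic cleavage of the phenolic MOM ether (TMSOTf, 2,2′-bipyridyl, CH2Cl2, 0 °C; then H2O), which spares the acid-sensitive diarylethylene, returns to the route at 7.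

Step 7. Cleavage of the non-chelated 4′-methyl ether may be incomplete, and long exposure to BBr3/HBr may give mixtures of lactone and ring-opened material or erode the benzylic centre. The fallback sets out from 9 and removes the two methyl groups by different mechanisms. BCl3 (CH2Cl2, −78 to 0 °C) should cleave only the chelated 5-methyl ether to give (10R)-5-hydroxy-2-(4-methoxyphenyl)-10-phenyl-9,10-dihydro-4H,8H-pyrano[2,3-h]chromene-4,8-dione F5. Sodium ethanethiolate (DMF, 130–150 °C) should then remove the 4′-methyl group by SN2 at carbon while opening the lactone. Aqueous hydroxide work-up and cold acidification to pH 3–4 come back to the route at 12; basic conditions do not endanger the non-enolisable stereocentre.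

**Further compounds**

F1 | step 6 | methyl (E)-3-[5-methoxy-7-(methoxymethoxy)-2-(4-methoxyphenyl)-4-oxochromen-8-yl]prop-2-enoate | COC(=O)/C=C/c1c(OCOC)cc(OC)c2c(=O)cc(-c3ccc(OC)cc3)oc12
F2 | step 6 | methyl (3R)-3-[5-methoxy-7-(methoxymethoxy)-2-(4-methoxyphenyl)-4-oxochromen-8-yl]-3-phenylpropanoate | COC(=O)C[C@H](c1ccccc1)c1c(OCOC)cc(OC)c2c(=O)cc(-c3ccc(OC)cc3)oc12
F3 | step 6 | methyl (3R)-3-[7-hydroxy-5-methoxy-2-(4-methoxyphenyl)-4-oxochromen-8-yl]-3-phenylpropanoate | COC(=O)C[C@H](c1ccccc1)c1c(O)cc(OC)c2c(=O)cc(-c3ccc(OC)cc3)oc12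
F4 | step 5 | 5-methoxy-7-(methoxymethoxy)-2-(4-methoxyphenyl)-8-(1-phenylethenyl)chromen-4-one | COCOc1cc(OC)c2c(=O)cc(-c3ccc(OC)cc3)oc2c1C(=C)c1ccccc1
F5 | step 7 | (10R)-5-hydroxy-2-(4-methoxyphenyl)-10-phenyl-9,10-dihydro-4H,8H-pyrano[2,3-h]chromene-4,8-dione | O=C1C[C@H](c2ccccc2)c2c(O1)cc(O)c1c(=O)cc(-c3ccc(OC)cc3)oc21
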